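The ratio I watched was Z gained over L lost once the feed had stopped, both as fractions of the L charged.

| flask | L | Q | D | E | temperature | remark | time |
|---|---|---|---|---|---|---|---|
| Tuesday's | 0.74 M (fed, over 8.0 min) | 0.65 M | 1.5 M | 10 mM | 85 °C | run made earlier |  |
| Sunday's | 0.91 M (fed, over 8.0 min) | 0.65 M | 1.5 M | 10 mM | 96 °C | run made earlier |  |
| Thursday's | 0.50 M (fed, over 8.0 min) | 0.56 M | 1.5 M | 10 mM | 85 °C | run made earlier |  |
| amber | 0.80 M | 0.400 M | 1.50 M | 10.0 mM | 90 °C | everything together at the start | 40 min |
| red | 0.50 M (fed, over 8.0 min) | 0.650 M | 1.50 M | 10.0 mM | 90 °C |  | 40 min |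

- Tuesday's (time / min: Z / %, L / %): 3.00: 1, 37; 6.00: 2, 68; 10.0: 7, 85; 12.0: 12, 81; 15.0: 16, 75; 20.0: 17, 62
- Sunday's (time / min: Z / %, L / %): 1.33: 2, 16; 4.00: 6, 43; 8.00: 12, 76; 10.0: 16, 66; 15.0: 27, 48; 20.0: 31, 32
- Thursday's (time / min: Z / %, L / %): 1.50: 0, 17; 3.00: 0, 34; 6.00: 1, 68; 10.0: 7, 81; 20.0: 18, 63

(readings scatter by 1.5 percentage points)

- the analysis behind the earlier runs scatters by 1.5 percentage points, standard deviation
- percentages count the whole charge, also what has not yet gone in

- which one finishes higher in amount of Z, in percent of the L charged ("neither" within 2 percentage points) (amber / red / neither)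
- amount of Z at the end, in percent of the L charged, amber
- amount of Z at the end, in percent of the L charged, red

I read the tables column against column. In Tuesday's run, from 10.0 min to 20.0 min, L fell 23 percentage points and Z rose 10 points. In Sunday's run, from 8.00 min to 20.0 min, L fell 44 points and Z rose 19 points. The ratio read 0.435 in Tuesday's run and 0.432 in Sunday's, although the temperatures differed. Thursday's run, with less Q, read 0.611, the wrong way, but on a fall of 18 points with a scatter of 1.5 points at each end. So I pooled the three into a share of 0.471.

Its odds, Z gained over the rest of the L lost, divided by Tuesday's charge of Q over charge of D, I called S, a selectivity factor: 2.05.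

The L columns gave the loss. Read as a first-order constant, Tuesday's L fell at 0.0316 /min and Thursday's, with less L and less Q, at 0.0251 /min, so I took the order in L as first. Sunday's gave 0.0721 /min, and between the two temperatures I took 0.0459 /min.

Counting red's feed from its midpoint left 19.1% of L, so my red came to 38.1%. Amber had Q over D of 0.267, so I reckoned for amber a share of 0.354, L left 15.9%, and Z 29.7%.

The forecast also chose red, but lower, with amber 20% and red 26%: “The catalyst seems to die, perhaps faster with more L”. Mine stood higher on both.

The flasks gave red as the higher, with amber 29.7% and red 40.2%.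

    L ⇌ X (K = 0.0610, k = 0.0430 /min, Ea = 97.0 kJ/mol, ΔH = −36.0 kJ/mol)
    Q + X → Z (k = 43.0 /M/min, Ea = 73.0 kJ/mol)
    D + X → G (k = 15.0 /M/min, Ea = 76.0 kJ/mol)
    L + E → J (k = 43.0 /M/min, Ea = 51.0 kJ/mol)
    (constants at 90 °C)

Red converted 78.5% of its L, and S at red's Q over D gives 36.9% from that, against the 40.2% found. The main reason red fell short of the whole charge was the path from D + X to G: with that path taken away, red gave 75.6% instead of 40.2%, and that gain is 59% of what was missing. The neighbour of amber charged with 1.6 M of Q has 18.0% of L left, and S gives it 56.3%; computed, it reached 59.2%.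

The runs were generated by integration with constants of no real substance, noise included.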